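Readings and results come from a simulation on assumed constants; the scatter is artificial.

The easy step is a division: for each set-up I take [target]/([target]+[isomer of the product]), the share that is asked for.

| flask | substrate | partner | protic impurity | initiator | remark | time |
|---|---|---|---|---|---|---|
| red | 10 mM | 11 mM | 3 mM | 0.31 mM | run made earlier |  |
| ochre | 5 mM | 11 mM | 3 mM | 0.31 mM | run made earlier |  |
| blue | 20 mM | 11 mM | 3 mM | 0.31 mM | run made earlier |  |
| green | 10 mM | 11 mM | 3 mM | 0.46 mM | run made earlier |  |
| north-west | 10 mM | 11.0 mM | 3.00 mM | 0.31 mM | one stirred flow tank at steady state, fed with the mixture as stated, mean residence time 30 h |  |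
| south | 10 mM | 11.0 mM | 3.00 mM | 0.31 mM | a closed flask charged with all of it at once and left for 30 h | 30 h |
| east | 10 mM (fed, over 30.0 h) | 11.0 mM | 3.00 mM | 0.31 mM | a stirred flask in which substrate is dosed at a steady rate over 30.0 h without added volume, worked up at 30 h | 30 h |
| north | 10 mM | 11.0 mM (fed, over 30.0 h) | 3.00 mM | 0.31 mM | all but partner at the start; partner goes in evenly over 30.0 h, the run ends at 30 h | 30 h |

| run | time / h | target / % | isomer of the product / % | substrate / % |
|---|---|---|---|---|
| red | 2.50 | 14.2 | 5.3 | 81.7 |
| red | 8.00 | 22.3 | 18.4 | 56.8 |
| red | 15.0 | 22.6 | 33.7 | 38.7 |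
| red | 20.0 | 25.4 | 40.4 | 31.8 |
| red | 30.0 | 23.2 | 48.2 | 24.3 |
| ochre | 1.50 | 20.1 | 2.0 | 75.5 |
| ochre | 5.00 | 38.7 | 21.9 | 42.5 |
| ochre | 8.00 | 41.8 | 37.7 | 18.8 |
| ochre | 12.0 | 40.5 | 50.9 | 2.6 |
| ochre | 20.0 | 32.0 | 62.5 | 1.7 |
| blue | 4.00 | 8.0 | 4.3 | 86.6 |
| blue | 8.00 | 11.2 | 8.9 | 77.6 |
| blue | 10.0 | 11.8 | 12.1 | 74.9 |
| blue | 15.0 | 13.1 | 17.3 | 69.9 |
| blue | 20.0 | 11.8 | 22.1 | 66.5 |
| green | 4.00 | 20.2 | 9.4 | 69.2 |
| green | 8.00 | 24.4 | 23.7 | 50.6 |
| green | 10.0 | 27.0 | 27.3 | 44.0 |
| green | 15.0 | 25.5 | 36.9 | 35.7 |
| green | 20.0 | 24.0 | 43.0 | 27.3 |

(scatter of a reading: 1 percentage point)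

* the set-up with the highest share of target in all that became target or isomer of the product, at the outlet or at the end ("none" if the first two lie within 2 percentage points) (north-west / south / east / north / none)
* share of target in all that became target or isomer of the product, at the outlet or at the end, north-west
* share of target in all that became target or isomer of the product, at the outlet or at the end, south
* share of target in all that became target or isomer of the product, at the outlet or at the end, east
* share of target in all that became target or isomer of the product, at the outlet or at the end, north

- the stated concentrations are those of everything mixed, before any reaction; amounts are the same in each set-up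
- the feed brings no volume worth counting
- the earlier runs were made in a closed, stirred flask

In the ochre run substrate reads 2.6% at 12.0 h and 1.7% at 20.0 h, and between those times the share falls from 44.3% to 33.9%. The red run's last reading, 32.5%, is lower than that, and I take it as my estimate of the floor, the equilibrium share. If the excess over this floor decays first order, ochre gives a constant of 0.269 h⁻¹. This is a rough reading, since the excess at 20.0 h is 1.4 percentage points against a scatter of 1 point.

Multiplying that constant by the 30 h gives x = 8.08, the relaxation number: how many times the excess shrinks by a factor e in the time given. Target of age a keeps e to the minus ka of its excess, and averaging this over ages is the one integration needed. The ages in a stirred tank give a factor of one over one plus x, so I expect 39.9% for north-west. Ages spread evenly give one minus e to the minus x, over x, so 40.8% for east and north if their target forms evenly.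

Is one number enough? At 20.0 h the even rule gives 45.0%, but ochre reads lower, at 33.9%, and at 8.00 h it already held 84.1% of the target and isomer of the product that it reads at 20.0 h. So the ochre run does not follow the even rule, and for south, also a closed flask, I keep the red reading, 32.5%.

The forecast gives 26%, 33%, 39% and 38% for north-west, south, east and north, and best none. On the tank it says “product stays long”. My tank figure is higher than the forecast's.

The set-ups give 39.2% in north-west, 34.3% in south, 36.7% in east and 46.1% in north, so the best is north.

    initiator → 2 initiating radical (k = 4.90 × 10⁻⁴ min⁻¹)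
    substrate + initiating radical → capped initiator + first chain carrier (k = 1.20 × 10⁵ M⁻¹ s⁻¹)
    partner + first chain carrier ⇌ target + second chain carrier (K = 0.150, k = 10000 M⁻¹ s⁻¹)
    substrate + second chain carrier → by-product + first chain carrier (k = 3.60 × 10⁵ M⁻¹ s⁻¹)
    2 first chain carrier → ended chains (k = 3.20 × 10⁸ M⁻¹ s⁻¹)
    target ⇌ isomer of the product (K = 2.10, k = 0.00330 min⁻¹)
    partner + protic impurity → quenched reagent (k = 12.0 M⁻¹ min⁻¹)

With the conversion of target into isomer of the product struck out, north-west gives 100%, which is the tank rule at x = 0. At 30 h north stands 14 points above my floor of 32.5%; carried on to 300 h it gets a further relaxation number of 72.6, and its share at that time is 32.3%.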